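Everything rests on building ring A, the 1,2,3,5-tetrasubstituted benzene (C1–OH, C2–CH2Ar, C3–OMe, C5–CH2CH2Ar), de novo instead of substituting a resorcinol. A thermal Danheiser benzannulation merges a 3-(arylethyl)cyclobutenone (C1, C4, C5, C6) with a benzyl-substituted methyl ynol ether (C2, C3): one operation forms the C1–C2 and C3–C4 bonds, closes the ring through C1–C6, and delivers the free OH and the OMe already differentiated, with the benzyl carbon locked between them and para to the chain. The precursor is the pair cyclobutenone plus ynol ether, each carrying its phenol as a benzyl ether; one hydrogenolysis then finishes the synthesis.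

Key step: step 5

Remark: the target has no stereocentre and is achiral, so "single enantiomer" is taken to mean the compound exactly as drawn; no stereocontrol is required.

Step 1
Reactants: 1 3-(benzyloxy)benzyl bromide; 2 1-(trimethylsilyl)propyne
Product: 5 1-(benzyloxy)-3-(but-3-yn-1-yl)benzene, via 3-(trimethylsilyl)propargyllithium 3 (not isolated), via silylalkyne 4 (not isolated)
Conditions: 2, n-BuLi, THF, −78 → −20 °C; 1, −78 °C → rt; then K2CO3, MeOH, rt
Reagents that add atoms: none
Why: Propargylic lithiation of 2, SN2 alkylation of the benzylic bromide and methoxide-mediated protodesilylation of the alkynylsilane should give the terminal alkyne without touching the aryl benzyl ether.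

Step 2
Reactants: 5 1-(benzyloxy)-3-(but-3-yn-1-yl)benzene; 6 trichloroacetyl chloride
Product: 8 3-{2-[3-(benzyloxy)phenyl]ethyl}-4,4-dichlorocyclobut-2-en-1-one, via dichloroketene 7 (not isolated)
Conditions: Zn–Cu couple, Et2O/DME, rt
Reagents that add atoms: none
Why: In this ketene–alkyne [2+2] cycloaddition the terminal alkyne carbon attacks the ketene carbonyl carbon, which places the chain at C3 of the cyclobutenone, while DME sequesters ZnCl2 away from the benzyloxyarene.

Step 3
Reactants: 8 3-{2-[3-(benzyloxy)phenyl]ethyl}-4,4-dichlorocyclobut-2-en-1-one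
Product: 9 3-{2-[3-(benzyloxy)phenyl]ethyl}cyclobut-2-en-1-one
Conditions: Zn dust, AcOH, TMEDA, EtOH, 0 °C → rt
Reagents that add atoms: none
Why: Buffered zinc reduction is the standard reductive dechlorination of 4,4-dichlorocyclobutenones, removing both C–Cl bonds through zinc enolates while the amine buffer suppresses double-bond migration and over-reduction.

Step 4
Reactants: 10 2-chloro-1,1-dimethoxyethane (chloroacetaldehyde dimethyl acetal); 11 4-(benzyloxy)benzyl bromide
Product: 13 1-(benzyloxy)-4-(3-methoxyprop-2-yn-1-yl)benzene, via lithium methoxyacetylide 12 (not isolated)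
Conditions: Et2NH (3.0 equiv), n-BuLi (3.0 equiv), THF, 0 °C; 10 (1.0 equiv), 0 °C → rt; then 11 (0.8 equiv), HMPA, −78 °C → rt; Et3N-deactivated silica
Reagents that add atoms: none
Why: Twofold elimination (MeOH, then HCl) and deprotonation of the chloroacetal by exactly three equivalents of lithium amide is the classical alkoxyacetylide synthesis, and SN2 C-alkylation by the reactive 4-alkoxybenzyl bromide in THF/HMPA should follow with no amide left to isomerize the product to an allenyl ether.

Step 5
Reactants: 9 3-{2-[3-(benzyloxy)phenyl]ethyl}cyclobut-2-en-1-one; 13 1-(benzyloxy)-4-(3-methoxyprop-2-yn-1-yl)benzene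
Product: 18 2-[4-(benzyloxy)benzyl]-5-{2-[3-(benzyloxy)phenyl]ethyl}-3-methoxyphenol, via vinylketene 14 (not isolated), via vinylcyclobutenone 15 (not isolated), via dienylketene 16 (not isolated), via cyclohexadienone 17 (not isolated)
Conditions: 9 (1.0 equiv), 13 (1.3 equiv), toluene, 80 °C then 110 °C, sealed tube, Ar; then K2CO3, MeOH, rt
Reagents that add atoms: none
Why: Danheiser benzannulation: 9 opens by reversible 4π-electrocyclic cleavage to vinylketene 14, which adds ynol ether 13 in a [2+2] cycloaddition to give vinylcyclobutenone 15; a second 4π opening gives dienylketene 16, which closes to cyclohexadienone 17 and tautomerizes to phenol 18. The closest known reaction type is exactly this thermal cyclobutenone/1-alkoxyalkyne aromatic annulation, which gives resorcinol monoethers. Ring A is closed by a thermal disrotatory 6π-electrocyclization (C1–C6) after the [2+2] step has formed C1–C2 and C3–C4. No stereocentre is created, since the sp3 carbons of 15 and 17 are lost on aromatization. The only selectivity needed is the orientation of the [2+2] step, and the methoxy group of 13 secures it by making the benzyl-bearing alkyne carbon the nucleophile that bonds to the ketene carbonyl carbon, so that the benzyl carbon ends up between the new OH and the OMe and the chain of 9 para to it. The methyl ynol ether has no β-hydrogen for retro-ene loss, the benzyl ethers keep phenols from capturing the ketenes, and the carbonate wash returns any product O-acylated by a ketene.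

Step 6
Reactants: 18 2-[4-(benzyloxy)benzyl]-5-{2-[3-(benzyloxy)phenyl]ethyl}-3-methoxyphenol
Product: 19 2-(4-hydroxybenzyl)-5-[2-(3-hydroxyphenyl)ethyl]-3-methoxyphenol (CNP0112925.0)
Conditions: H2 (1 atm), 10% Pd/C, EtOAc/MeOH, rt
Reagents that add atoms: none
Why: Catalytic hydrogenolysis of both aryl benzyl ethers over Pd/C at ambient pressure should leave the diarylmethane and bibenzyl C–C bonds and the methyl ether untouched.

Compound list
1 | 3-(benzyloxy)benzyl bromide [1-(benzyloxy)-3-(bromomethyl)benzene] | BrCc1cccc(OCc2ccccc2)c1 | starting material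
2 | 1-(trimethylsilyl)propyne [trimethyl(prop-1-yn-1-yl)silane] | CC#C[Si](C)(C)C | starting material
3 | [3-(trimethylsilyl)prop-2-yn-1-yl]lithium | [Li]CC#C[Si](C)(C)C | intermediate
4 | {4-[3-(benzyloxy)phenyl]but-1-yn-1-yl}trimethylsilane | C[Si](C)(C)C#CCCc1cccc(OCc2ccccc2)c1 | intermediate
5 | 1-(benzyloxy)-3-(but-3-yn-1-yl)benzene | C#CCCc1cccc(OCc2ccccc2)c1 | intermediate
6 | trichloroacetyl chloride | ClC(=O)C(Cl)(Cl)Cl | starting material
7 | dichloroketene | ClC(Cl)=C=O | intermediate
8 | 3-{2-[3-(benzyloxy)phenyl]ethyl}-4,4-dichlorocyclobut-2-en-1-one | O=C1C=C(CCc2cccc(OCc3ccccc3)c2)C1(Cl)Cl | intermediate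
9 | 3-{2-[3-(benzyloxy)phenyl]ethyl}cyclobut-2-en-1-one | O=C1C=C(CCc2cccc(OCc3ccccc3)c2)C1 | intermediate
10 | 2-chloro-1,1-dimethoxyethane | COC(CCl)OC | starting material
11 | 4-(benzyloxy)benzyl bromide [1-(benzyloxy)-4-(bromomethyl)benzene] | BrCc1ccc(OCc2ccccc2)cc1 | starting material
12 | lithium methoxyacetylide | [Li]C#COC | intermediate
13 | 1-(benzyloxy)-4-(3-methoxyprop-2-yn-1-yl)benzene | COC#CCc1ccc(OCc2ccccc2)cc1 | intermediate
14 | 5-[3-(benzyloxy)phenyl]-3-methylidenepent-1-en-1-one (vinylketene) | O=C=CC(=C)CCc1cccc(OCc2ccccc2)c1 | intermediate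
15 | 2-[4-(benzyloxy)benzyl]-4-{4-[3-(benzyloxy)phenyl]but-1-en-2-yl}-3-methoxycyclobut-2-en-1-one | COC1=C(Cc2ccc(OCc3ccccc3)cc2)C(=O)C1C(=C)CCc1cccc(OCc2ccccc2)c1 | intermediate
16 | (3E)-2-[4-(benzyloxy)benzyl]-5-{2-[3-(benzyloxy)phenyl]ethyl}-3-methoxyhexa-1,3,5-trien-1-one (dienylketene; ketene carbon and vinyl group cis) | O=C=C(Cc1ccc(OCc2ccccc2)cc1)/C(OC)=C\C(=C)CCc1cccc(OCc2ccccc2)c1 | intermediate
17 | 2-[4-(benzyloxy)benzyl]-5-{2-[3-(benzyloxy)phenyl]ethyl}-3-methoxycyclohexa-2,4-dien-1-one | COC1=C(Cc2ccc(OCc3ccccc3)cc2)C(=O)CC(CCc2cccc(OCc3ccccc3)c2)=C1 | intermediate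
18 | 2-[4-(benzyloxy)benzyl]-5-{2-[3-(benzyloxy)phenyl]ethyl}-3-methoxyphenol | COc1cc(CCc2cccc(OCc3ccccc3)c2)cc(O)c1Cc1ccc(OCc2ccccc2)cc1 | intermediate
19 | 2-(4-hydroxybenzyl)-5-[2-(3-hydroxyphenyl)ethyl]-3-methoxyphenol (achiral) | COc1cc(CCc2cccc(O)c2)cc(O)c1Cc1ccc(O)cc1 | target

Total step count: 6
Longest linear sequence: 5 steps (steps 1, 2, 3, 5, 6, from 1 to 19); step 4 is the convergent branch.

Steps most likely to fail

Step 5. The vinylketene may oligomerize or be captured by phenol that has already formed faster than it undergoes the [2+2] step, and the ynol ether may isomerize or decompose on prolonged heating. The fallback takes ring A from a preformed arene; it sets out from 1 (drawing also on 11) and comes back to the route at 19.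
- Arbuzov reaction of 1 with triethyl phosphite (neat, 130 °C) should give diethyl [3-(benzyloxy)benzyl]phosphonate F1.
- Horner–Wadsworth–Emmons olefination of commercial 4-bromo-3,5-dimethoxybenzaldehyde with F1 (NaH, THF) should give 5-{(E)-2-[3-(benzyloxy)phenyl]ethenyl}-2-bromo-1,3-dimethoxybenzene F2.
- Zinc insertion into 11 (Zn dust, LiCl, THF) should give 4-(benzyloxy)benzylzinc bromide F3.
- Negishi coupling of F3 with F2 (Pd(OAc)2, SPhos, THF, 60 °C) should give 5-{(E)-2-[3-(benzyloxy)phenyl]ethenyl}-2-[4-(benzyloxy)benzyl]-1,3-dimethoxybenzene F4.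
- Hydrogenation over Pd/C should saturate the alkene and remove both benzyl groups to give 3-{2-[4-(4-hydroxybenzyl)-3,5-dimethoxyphenyl]ethyl}phenol F5.
- Mono-demethylation of F5 with NaSEt in DMF at 150 °C should give 19; it should stop after the first methyl group because ring A then carries a deactivating phenoxide.

Step 4. C-alkylation of the lithium alkoxyacetylide may be sluggish, the doubly activated CH2 of the product may undergo base-mediated propargyl-to-allenyl isomerization, and the ynol ether may hydrolyse on purification. The fallback puts the oxygen on a preformed alkyne as a silyl ether; it sets out from 11 and comes back to the route at 18.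
- Copper-catalysed coupling of 11 with ethynylmagnesium bromide (CuBr cat., THF) should give 1-(benzyloxy)-4-(prop-2-yn-1-yl)benzene F6.
- Acetylide oxidation of F6 to the ynolate (n-BuLi, THF, −78 °C; lithium tert-butyl peroxide) and O-silylation with TIPSOTf should give ({3-[4-(benzyloxy)phenyl]prop-1-yn-1-yl}oxy)triisopropylsilane F7.
- The same thermal benzannulation of 9 with F7 should give 2-[4-(benzyloxy)benzyl]-5-{2-[3-(benzyloxy)phenyl]ethyl}-3-[(triisopropylsilyl)oxy]phenol F8.
- O-methylation of the free phenol (MeI, K2CO3, acetone) should give {2-[4-(benzyloxy)benzyl]-5-{2-[3-(benzyloxy)phenyl]ethyl}-3-methoxyphenoxy}triisopropylsilane F9.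
- TBAF in THF should then give 18, because the two oxygen positions of ring A are interchangeable by the symmetry of the substitution pattern.

Step 2. Dichloroketene may polymerize, zinc chloride may promote side reactions of the electron-rich benzyloxyarene, and the dechlorination that follows may over-reduce or shift the ring double bond. The fallback uses a keteniminium [2+2] cycloaddition and needs no chlorine; it sets out from 5 and comes back to the route at 9, bypassing 8.
- Compound 5 with N,N-dimethylacetamide, Tf2O and 2,4,6-collidine in refluxing 1,2-dichloroethane should give N-(3-{2-[3-(benzyloxy)phenyl]ethyl}cyclobut-2-en-1-ylidene)-N-methylmethanaminium triflate F10.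
- Hydrolysis of F10 with aqueous NaHCO3 should give 9.

Further compounds
F1 | step 5 | diethyl [3-(benzyloxy)benzyl]phosphonate | CCOP(=O)(Cc1cccc(OCc2ccccc2)c1)OCC
F2 | step 5 | 5-{(E)-2-[3-(benzyloxy)phenyl]ethenyl}-2-bromo-1,3-dimethoxybenzene | COc1cc(/C=C/c2cccc(OCc3ccccc3)c2)cc(OC)c1Br
F3 | step 5 | 4-(benzyloxy)benzylzinc bromide | Br[Zn]Cc1ccc(OCc2ccccc2)cc1
F4 | step 5 | 5-{(E)-2-[3-(benzyloxy)phenyl]ethenyl}-2-[4-(benzyloxy)benzyl]-1,3-dimethoxybenzene | COc1cc(/C=C/c2cccc(OCc3ccccc3)c2)cc(OC)c1Cc1ccc(OCc2ccccc2)cc1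
F5 | step 5 | 3-{2-[4-(4-hydroxybenzyl)-3,5-dimethoxyphenyl]ethyl}phenol | COc1cc(CCc2cccc(O)c2)cc(OC)c1Cc1ccc(O)cc1
F6 | step 4 | 1-(benzyloxy)-4-(prop-2-yn-1-yl)benzene | C#CCc1ccc(OCc2ccccc2)cc1
F7 | step 4 | ({3-[4-(benzyloxy)phenyl]prop-1-yn-1-yl}oxy)triisopropylsilane | CC(C)[Si](OC#CCc1ccc(OCc2ccccc2)cc1)(C(C)C)C(C)C
F8 | step 4 | 2-[4-(benzyloxy)benzyl]-5-{2-[3-(benzyloxy)phenyl]ethyl}-3-[(triisopropylsilyl)oxy]phenol | CC(C)[Si](Oc1cc(CCc2cccc(OCc3ccccc3)c2)cc(O)c1Cc1ccc(OCc2ccccc2)cc1)(C(C)C)C(C)C
F9 | step 4 | {2-[4-(benzyloxy)benzyl]-5-{2-[3-(benzyloxy)phenyl]ethyl}-3-methoxyphenoxy}triisopropylsilane | COc1cc(CCc2cccc(OCc3ccccc3)c2)cc(O[Si](C(C)C)(C(C)C)C(C)C)c1Cc1ccc(OCc2ccccc2)cc1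
F10 | step 2 | N-(3-{2-[3-(benzyloxy)phenyl]ethyl}cyclobut-2-en-1-ylidene)-N-methylmethanaminium triflate | C[N+](C)=C1C=C(CCc2cccc(OCc3ccccc3)c2)C1.[O-]S(=O)(=O)C(F)(F)F
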